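**Plan**

- Retrosynthesis: remove the O9 senecioate and the O6 silyl ether. Cut the C7–C8 bond, which is common to the ten-membered carbocycle (ring A) and the γ-lactone (ring B), together with the lactone C12–O8 bond. This gives an acyclic C8 aldehyde with a 2-(bromomethyl)enoate at C7/C11/C13. Cut that chain at C7–C11, C6–C7, C5–C6/C4–C15, C10–C14 and C8–C9, back to hepta-1,6-diyne.
- Forward: the chain is grown linearly from the diyne (C8 and C6 from formaldehyde, C14 and C15 from Me3Al, C7 from a vinyl Grignard reagent, C11–C13 from methyl acrylate). Rings A and B then arise together in one chromium-mediated step. Acylation of O9 and desilylation of O6 finish the route.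
- Enabling feature: the array O8–C8–C7–C11(=C13H2)–C12(=O) of the cis-fused α-methylene-γ-butyrolactone is the product pattern of a 2-(methoxycarbonyl)allyl-metal addition to an aldehyde. Closing C7–C8 from a C13 allylic bromide and a C8 aldehyde should therefore create ring A, ring B, the exocyclic methylene and both ring-fusion stereocentres at a stroke.
- Stereochemistry: C9/C10 from a Sharpless epoxidation (L-(+)-tartrate) and its invertive opening by Me3Al; C4/C5 from a second Sharpless epoxidation (D-(−)-tartrate); C6 from Felkin–Anh addition to the epoxy aldehyde; C7/C8 in the cyclisation, from allylic 1,3-strain at C6 and a chair transition state.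

Key step: step 15

Remark: atom numbers are the germacrane numbers of the target (ring carbons C1–C10; lactone carbons C11, C12, C13; C14 is the methyl on C10, C15 the methyl on C4).

**Route**

Step 1
Reactants: 1 hepta-1,6-diyne
Product: 3 octa-2,7-diyn-1-ol, via lithium acetylide 2 (not isolated)
Conditions: n-BuLi (1 equiv), 1 in excess, THF, −78 °C; then (CH2O)n, −78 to 23 °C
Reagents that add atoms: formaldehyde (as paraformaldehyde), C=O
Why: Deprotonation of one terminal alkyne and 1,2-addition of the acetylide to formaldehyde (acetylide hydroxymethylation) should give the mono-propargylic alcohol, the excess of diyne keeping double addition low, and no stereocentre is formed.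

Step 2
Reactants: 3 octa-2,7-diyn-1-ol
Product: 4 (E)-oct-2-en-7-yn-1-ol
Conditions: NaAlH2(OCH2CH2OCH3)2, THF, 0 to 23 °C; aqueous NaOH work-up
Reagents that add atoms: none
Why: Hydroxyl-directed trans-hydroalumination of the propargylic alcohol followed by protonolysis should give only the E-allylic alcohol, while the isolated terminal alkyne is merely deprotonated and returns on work-up.

Step 3
Reactants: 4 (E)-oct-2-en-7-yn-1-ol
Product: 5 ((2S,3S)-3-(pent-4-yn-1-yl)oxiran-2-yl)methanol
Conditions: Ti(OiPr)4 (10 mol %), L-(+)-diethyl tartrate (12 mol %), t-BuOOH, 4 Å molecular sieves, CH2Cl2, −20 °C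
Reagents that add atoms: tert-butyl hydroperoxide, CC(C)(C)OO
Why: Sharpless asymmetric epoxidation of the E-allylic alcohol delivers oxygen to the face fixed by the L-(+)-tartrate ligand, which sets C9 and C10 as the (2S,3S)-epoxy alcohol and leaves the alkyne alone.

Step 4
Reactants: 5 ((2S,3S)-3-(pent-4-yn-1-yl)oxiran-2-yl)methanol
Product: 6 (2R,3R)-3-methyloct-7-yne-1,2-diol
Conditions: Me3Al (3 equiv), hexane–CH2Cl2, 0 to 23 °C
Reagents that add atoms: trimethylaluminium, C[Al](C)C
Why: The aluminium alkoxide of the 2,3-epoxy alcohol directs methyl transfer to the distal epoxide carbon (C10) with inversion (regioselective organoaluminium opening of a 2,3-epoxy alcohol), which gives the 1,2-diol with the C9 hydroxyl and the C10 methyl anti and leaves C9 untouched.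

Step 5
Reactants: 6 (2R,3R)-3-methyloct-7-yne-1,2-diol
Product: 7 (2R,3R)-3-methyl-1,2-bis(triethylsilyloxy)oct-7-yne
Conditions: Et3SiCl, imidazole, DMF, 0 to 23 °C
Reagents that add atoms: chlorotriethylsilane, CC[Si](Cl)(CC)CC
Why: Standard silylation of both hydroxyls gives a protecting pattern that tolerates organoaluminium reagents and can later be cleaved at the primary position alone.

Step 6
Reactants: 7 (2R,3R)-3-methyl-1,2-bis(triethylsilyloxy)oct-7-yne
Product: 10 (2E,7R,8R)-3,7-dimethyl-8,9-bis(triethylsilyloxy)non-2-en-1-ol, via alkenylalane 8 (not isolated), via lithium aluminate 9 (not isolated)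
Conditions: Me3Al, Cp2ZrCl2 (25 mol %), CH2Cl2, 0 to 23 °C; solvent exchange to THF, n-BuLi, −78 °C; (CH2O)n, −78 to 23 °C
Reagents that add atoms: trimethylaluminium, C[Al](C)C; formaldehyde (as paraformaldehyde), C=O
Why: Zirconium-catalysed syn-carboalumination of the terminal alkyne (Negishi carboalumination) puts methyl on C4 and aluminium on C5 on the same side, and the ate complex adds to formaldehyde with retention, so the E-trisubstituted allylic alcohol should result.

Step 7
Reactants: 10 (2E,7R,8R)-3,7-dimethyl-8,9-bis(triethylsilyloxy)non-2-en-1-ol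
Product: 11 (4R,5R)-epoxy alcohol
Conditions: Ti(OiPr)4 (10 mol %), D-(−)-diethyl tartrate (12 mol %), t-BuOOH, 4 Å molecular sieves, CH2Cl2, −20 °C
Reagents that add atoms: tert-butyl hydroperoxide, CC(C)(C)OO
Why: Sharpless asymmetric epoxidation of the E-trisubstituted allylic alcohol under control of the D-(−)-tartrate ligand should set C4 and C5 (both R), the remote C9 and C10 centres having no influence.

Step 8
Reactants: 11 (4R,5R)-epoxy alcohol
Product: 12 α,β-epoxy aldehyde (C6 aldehyde)
Conditions: Dess–Martin periodinane, NaHCO3, CH2Cl2, 0 to 23 °C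
Reagents that add atoms: none
Why: Buffered Dess–Martin oxidation converts the primary epoxy alcohol into the epoxy aldehyde without acid that could open the epoxide or base that could epimerise C5.

Step 9
Reactants: 12 α,β-epoxy aldehyde
Product: 13 (6R)-vinyl carbinol
Conditions: CH2=CHMgBr, THF, −78 °C
Reagents that add atoms: vinylmagnesium bromide, C=C[Mg]Br
Why: Grignard addition to the α,β-epoxy aldehyde should follow the Felkin–Anh model with the epoxide C5–O bond anti to the incoming vinyl group, giving the anti (erythro) epoxy alcohol with C6 R, and the minor C6 epimer should be separable by chromatography.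

Step 10
Reactants: 13 (6R)-vinyl carbinol
Product: 14 O6 tert-butyldimethylsilyl ether
Conditions: t-BuMe2SiOTf, 2,6-lutidine, CH2Cl2, −78 °C
Reagents that add atoms: tert-butyldimethylsilyl trifluoromethanesulfonate, CC(C)(C)[Si](C)(C)OS(=O)(=O)C(F)(F)F
Why: Silyl triflate silylation at low temperature with a hindered base protects the hindered secondary hydroxyl next to the epoxide with a group that outlasts the triethylsilyl ethers.

Step 11
Reactants: 14 O6 tert-butyldimethylsilyl ether
Product: 16 α-silyloxy aldehyde (C7 aldehyde), via ozonide 15 (not isolated)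
Conditions: O3, CH2Cl2, −78 °C; then PPh3, −78 to 23 °C
Reagents that add atoms: ozone, [O-][O+]=O
Why: Ozonolysis of the only alkene in the molecule with reductive work-up gives the C7 aldehyde without touching the C6 stereocentre.

Step 12
Reactants: 16 α-silyloxy aldehyde; 17 methyl acrylate
Product: 18 Morita–Baylis–Hillman adduct (mixture of C7 epimers)
Conditions: DABCO (1 equiv), methyl acrylate (neat, excess), 23 °C
Reagents that add atoms: none
Why: The Morita–Baylis–Hillman reaction of the activated α-silyloxy aldehyde builds C11–C13 onto C7, and the new carbinol centre at C7 need not be controlled because it becomes sp2 in the next step.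

Step 13
Reactants: 18 Morita–Baylis–Hillman adduct
Product: 19 (Z)-2-(bromomethyl)enoate
Conditions: N-bromosuccinimide, Me2S, CH2Cl2, 0 to 23 °C
Reagents that add atoms: N-bromosuccinimide, O=C1CCC(=O)N1Br
Why: Activation of the allylic hydroxyl as an alkoxysulfonium ion and SN2′ attack of bromide at C13 should give the rearranged primary allylic bromide as the favoured trisubstituted enoate in which C6 is cis to the bromomethyl group.

Step 14
Reactants: 19 (Z)-2-(bromomethyl)enoate
Product: 20 C8 aldehyde (cyclisation precursor)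
Conditions: (COCl)2, DMSO, CH2Cl2, −78 to −40 °C; i-Pr2NEt, −78 to 0 °C
Reagents that add atoms: none
Why: Under Swern conditions the chlorosulfonium reagent cleaves the less hindered primary triethylsilyl ether and oxidises it in place (direct Swern oxidation of a primary silyl ether), while the secondary silyl ethers stay and the hindered amine at low temperature spares the allylic bromide.

Step 15
Reactants: 20 C8 aldehyde
Product: 23 cis-fused silyl-protected epoxy germacranolide, via allylchromium species 21 (not isolated), via chromium alkoxide 22 (not isolated)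
Conditions: CrCl2 (10 equiv), THF, 23 °C, 20 added by syringe pump to a final 2 mM; aqueous NH4Cl work-up
Reagents that add atoms: none
Why: Two equivalents of CrCl2 reduce the allylic C13–Br bond of 20 to the allylchromium species 21 (trivalent chromium), which adds through its γ-carbon C7 to the C8 aldehyde in a closed six-membered chair transition state, and the chromium alkoxide 22 then acylates on the neighbouring C12 methyl ester, releasing methanol and giving lactone 23. The closest known reaction type is the intramolecular Nozaki–Hiyama–Kishi (chromium Barbier) addition of 2-(alkoxycarbonyl)allyl bromides to aldehydes, which is established for ten-membered carbocycles fused to α-methylene lactones. Ring A closes by 10-exo-trig attack of C7 on the C8 carbonyl and ring B by 5-exo-trig attack of O8 on C12. C7 is controlled by the C6 stereocentre: allylic 1,3-strain holds H6 in the plane of the C7=C11 bond, the silyloxy group and C5 then flank opposite faces, and the aldehyde, tethered through C5, can reach only the C5 face (anti to the silyloxy group), which is the configuration that is 7R in 27. C8 is controlled by the chair, in which C6 is pseudo-axial (it is cis to the CH2Cr carbon) and C9 pseudo-equatorial, so the 7,8-syn adduct with H7 and H8 cis, hence the cis-fused lactone with 8R, should result. The step needs the aldehyde face to be chosen against the Felkin–Anh bias of the C9 silyloxy group and cyclisation to outrun oligomerisation; the first is secured by the combined allyl-face and chair control with a non-chelating, weakly face-selective chromium reagent, the second by slow addition at high dilution.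

Step 16
Reactants: 23 cis-fused silyl-protected epoxy germacranolide
Product: 24 C9 hydroxy lactone
Conditions: HF·pyridine, pyridine, THF, 0 °C
Reagents that add atoms: none
Why: Buffered fluoride desilylation removes the more labile secondary triethylsilyl ether at O9 and should leave the tert-butyldimethylsilyl ether at O6, the epoxide and the lactone intact.

Step 17
Reactants: 24 C9 hydroxy lactone; 25 3-methylbut-2-enoyl chloride
Product: 26 O9 senecioate O6 silyl ether
Conditions: pyridine, DMAP (cat.), CH2Cl2, 0 to 23 °C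
Reagents that add atoms: none
Why: Nucleophile-catalysed acylation of the only free hydroxyl (O9) installs the senecioate, the weak base pyridine avoiding vinylketene formation that would deconjugate the acyl group.

Step 18
Reactants: 26 O9 senecioate O6 silyl ether
Product: 27 CNP0214930.1
Conditions: HF·pyridine, THF, 0 to 23 °C
Reagents that add atoms: none
Why: Acidic fluoride desilylation frees O6 without the basic conditions that could cause Payne rearrangement of the epoxy alcohol or migration of the lactone or the ester.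

**Compound list**

1 | hepta-1,6-diyne | C#CCCCC#C | starting material
2 | lithium hepta-1,6-diyn-1-ide | [Li]C#CCCCC#C | intermediate
3 | octa-2,7-diyn-1-ol | OCC#CCCCC#C | intermediate
4 | (E)-oct-2-en-7-yn-1-ol | OC/C=C/CCCC#C | intermediate
5 | ((2S,3S)-3-(pent-4-yn-1-yl)oxiran-2-yl)methanol | OC[C@@H]1O[C@H]1CCCC#C | intermediate
6 | (2R,3R)-3-methyloct-7-yne-1,2-diol | OC[C@H](O)[C@H](C)CCCC#C | intermediate
7 | (2R,3R)-3-methyl-1,2-bis(triethylsilyloxy)oct-7-yne | CC[Si](CC)(CC)OC[C@H](O[Si](CC)(CC)CC)[C@H](C)CCCC#C | intermediate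
8 | dimethyl[(1E,6R,7R)-2,6-dimethyl-7,8-bis(triethylsilyloxy)oct-1-en-1-yl]alane | CC[Si](CC)(CC)OC[C@H](O[Si](CC)(CC)CC)[C@H](C)CCC/C(C)=C/[Al](C)C | intermediate
9 | lithium butyl(dimethyl)[(1E,6R,7R)-2,6-dimethyl-7,8-bis(triethylsilyloxy)oct-1-en-1-yl]aluminate | CC[Si](CC)(CC)OC[C@H](O[Si](CC)(CC)CC)[C@H](C)CCC/C(C)=C/[Al-](C)(C)CCCC.[Li+] | intermediate
10 | (2E,7R,8R)-3,7-dimethyl-8,9-bis(triethylsilyloxy)non-2-en-1-ol | CC[Si](CC)(CC)OC[C@H](O[Si](CC)(CC)CC)[C@H](C)CCC/C(C)=C/CO | intermediate
11 | ((2R,3R)-3-methyl-3-[(4R,5R)-4-methyl-5,6-bis(triethylsilyloxy)hexyl]oxiran-2-yl)methanol | CC[Si](CC)(CC)OC[C@H](O[Si](CC)(CC)CC)[C@H](C)CCC[C@@]1(C)O[C@@H]1CO | intermediate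
12 | (2S,3R)-3-methyl-3-[(4R,5R)-4-methyl-5,6-bis(triethylsilyloxy)hexyl]oxirane-2-carbaldehyde | CC[Si](CC)(CC)OC[C@H](O[Si](CC)(CC)CC)[C@H](C)CCC[C@@]1(C)O[C@@H]1C=O | intermediate
13 | (1R)-1-{(2R,3R)-3-methyl-3-[(4R,5R)-4-methyl-5,6-bis(triethylsilyloxy)hexyl]oxiran-2-yl}prop-2-en-1-ol | CC[Si](CC)(CC)OC[C@H](O[Si](CC)(CC)CC)[C@H](C)CCC[C@@]1(C)O[C@@H]1[C@H](O)C=C | intermediate
14 | tert-butyldimethylsilyl ether of 13 at O6 (C6 R) | CC[Si](CC)(CC)OC[C@H](O[Si](CC)(CC)CC)[C@H](C)CCC[C@@]1(C)O[C@@H]1[C@H](O[Si](C)(C)C(C)(C)C)C=C | intermediate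
15 | secondary ozonide of 14 (1,2,4-trioxolane at C7) | CC[Si](CC)(CC)OC[C@H](O[Si](CC)(CC)CC)[C@H](C)CCC[C@@]1(C)O[C@@H]1[C@H](O[Si](C)(C)C(C)(C)C)C1OCOO1 | intermediate
16 | (2S)-2-(tert-butyldimethylsilyloxy)-2-{(2R,3R)-3-methyl-3-[(4R,5R)-4-methyl-5,6-bis(triethylsilyloxy)hexyl]oxiran-2-yl}acetaldehyde | CC[Si](CC)(CC)OC[C@H](O[Si](CC)(CC)CC)[C@H](C)CCC[C@@]1(C)O[C@@H]1[C@H](O[Si](C)(C)C(C)(C)C)C=O | intermediate
17 | methyl acrylate | C=CC(=O)OC | starting material
18 | methyl (4R)-4-(tert-butyldimethylsilyloxy)-3-hydroxy-2-methylidene-4-{(2R,3R)-3-methyl-3-[(4R,5R)-4-methyl-5,6-bis(triethylsilyloxy)hexyl]oxiran-2-yl}butanoate, both C3 epimers | CC[Si](CC)(CC)OC[C@H](O[Si](CC)(CC)CC)[C@H](C)CCC[C@@]1(C)O[C@@H]1[C@H](O[Si](C)(C)C(C)(C)C)C(O)C(=C)C(=O)OC | intermediate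
19 | methyl (2Z,4R)-2-(bromomethyl)-4-(tert-butyldimethylsilyloxy)-4-{(2R,3R)-3-methyl-3-[(4R,5R)-4-methyl-5,6-bis(triethylsilyloxy)hexyl]oxiran-2-yl}but-2-enoate | CC[Si](CC)(CC)OC[C@H](O[Si](CC)(CC)CC)[C@H](C)CCC[C@@]1(C)O[C@@H]1[C@H](O[Si](C)(C)C(C)(C)C)/C=C(\CBr)C(=O)OC | intermediate
20 | methyl (2Z,4R)-2-(bromomethyl)-4-(tert-butyldimethylsilyloxy)-4-{(2R,3R)-3-methyl-3-[(4R,5R)-4-methyl-6-oxo-5-(triethylsilyloxy)hexyl]oxiran-2-yl}but-2-enoate | O=C[C@H](O[Si](CC)(CC)CC)[C@H](C)CCC[C@@]1(C)O[C@@H]1[C@H](O[Si](C)(C)C(C)(C)C)/C=C(\CBr)C(=O)OC | intermediate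
21 | allylchromium species: 20 with CrCl2 on C13 in place of bromine | O=C[C@H](O[Si](CC)(CC)CC)[C@H](C)CCC[C@@]1(C)O[C@@H]1[C@H](O[Si](C)(C)C(C)(C)C)/C=C(\C[Cr](Cl)Cl)C(=O)OC | intermediate
22 | ten-membered 7,8-syn alkoxide (O8–CrCl2) with C11=C13 methylidene and C12 methyl ester, (4R,5R,6R,7R,8R,9R,10R) | COC(=O)C(=C)[C@H]1[C@@H](O[Cr](Cl)Cl)[C@H](O[Si](CC)(CC)CC)[C@H](C)CCC[C@@]2(C)O[C@@H]2[C@@H]1O[Si](C)(C)C(C)(C)C | intermediate
23 | (4R,5R,6R,7S,8R,9R,10R)-6-(tert-butyldimethylsilyloxy)-4,5-epoxy-9-(triethylsilyloxy)germacr-11(13)-en-12,8-olide | C=C1C(=O)O[C@H]2[C@H](O[Si](CC)(CC)CC)[C@H](C)CCC[C@@]3(C)O[C@@H]3[C@H](O[Si](C)(C)C(C)(C)C)[C@@H]12 | intermediate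
24 | (4R,5R,6R,7S,8R,9R,10R)-6-(tert-butyldimethylsilyloxy)-4,5-epoxy-9-hydroxygermacr-11(13)-en-12,8-olide | C=C1C(=O)O[C@H]2[C@H](O)[C@H](C)CCC[C@@]3(C)O[C@@H]3[C@H](O[Si](C)(C)C(C)(C)C)[C@@H]12 | intermediate
25 | 3-methylbut-2-enoyl chloride | CC(C)=CC(Cl)=O | starting material
26 | (4R,5R,6R,7S,8R,9R,10R)-6-(tert-butyldimethylsilyloxy)-4,5-epoxy-9-(3-methylbut-2-enoyloxy)germacr-11(13)-en-12,8-olide | C=C1C(=O)O[C@H]2[C@H](OC(=O)C=C(C)C)[C@H](C)CCC[C@@]3(C)O[C@@H]3[C@H](O[Si](C)(C)C(C)(C)C)[C@@H]12 | intermediate
27 | CNP0214930.1, (4R,5R,6R,7R,8R,9R,10R)-4,5-epoxy-6-hydroxy-9-(3-methylbut-2-enoyloxy)germacr-11(13)-en-12,8-olide | C=C1C(=O)O[C@H]2[C@H](OC(=O)C=C(C)C)[C@H](C)CCC[C@@]3(C)O[C@@H]3[C@H](O)[C@@H]12 | target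

**Step count and risks**

Total steps: 18. Longest linear sequence: 18 steps (from 1).

Steps most likely to fail:

Step 15 (ring closure). The aldehyde may be attacked on the wrong face, because the C9 silyloxy group is mismatched with the allyl fragment in the Felkin–Anh sense. The allylchromium species may also lose the C6 silyloxy group by 1,4-elimination, or oligomerise before it cyclises. Fallback, from 20 back to 24: the C9 triethylsilyl ether of 20 would be cleaved with HF·pyridine–pyridine in THF at 0 °C to give the α-hydroxy aldehyde F1. F1 would be cyclised under aqueous Barbier conditions (indium powder, THF–water, high dilution). There the free C9 hydroxyl and the aldehyde oxygen chelate the metal, so chelation and not the Felkin–Anh preference fixes the aldehyde face (8,9-syn), and the mild medium disfavours elimination. The ten-membered dihydroxy ester F2 should lactonise through O8 on silica gel or with a trace of acid, which rejoins the route at 24.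

Step 12 (Morita–Baylis–Hillman). During the long exposure to the amine, the enolisable α-silyloxy aldehyde may open the C4–C5 epoxide by β-elimination, epimerise at C6, or simply not react. Fallback, from 16 back to 18: a preformed, non-basic nucleophile would be used instead. Methyl 2-(diisobutylalumanyl)prop-2-enoate F3, made from methyl propiolate and i-Bu2AlH with N-methylmorpholine N-oxide in THF at 0 °C (hydroalumination at the α-carbon), should add to aldehyde 16 within hours at 0 °C and give the same hydroxy ester 18 after work-up.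

Step 14 (direct Swern oxidation). The activated allylic bromide may alkylate the amine base, bromide may exchange for chloride, or the secondary triethylsilyl ether may be cleaved as well. Fallback, from 19 back to 20: the primary triethylsilyl ether alone would be removed with HF·pyridine–pyridine in THF at −20 °C to give the primary alcohol F4, and F4 would be oxidised with Dess–Martin periodinane buffered with NaHCO3, which needs no amine base, to reach aldehyde 20.

Further compounds
F1 | step 15 | methyl (2Z,4R)-2-(bromomethyl)-4-(tert-butyldimethylsilyloxy)-4-{(2R,3R)-3-[(4R,5R)-5-hydroxy-4-methyl-6-oxohexyl]-3-methyloxiran-2-yl}but-2-enoate | O=C[C@H](O)[C@H](C)CCC[C@@]1(C)O[C@@H]1[C@H](O[Si](C)(C)C(C)(C)C)/C=C(\CBr)C(=O)OC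
F2 | step 15 | ten-membered 8,9-dihydroxy ester with C11=C13 methylidene, C12 methyl ester and O6 tert-butyldimethylsilyl ether, (4R,5R,6R,7S,8R,9R,10R) | COC(=O)C(=C)[C@H]1[C@@H](O)[C@H](O)[C@H](C)CCC[C@@]2(C)O[C@@H]2[C@@H]1O[Si](C)(C)C(C)(C)C
F3 | step 12 | methyl 2-(diisobutylalumanyl)prop-2-enoate | C=C(C(=O)OC)[Al](CC(C)C)CC(C)C
F4 | step 14 | methyl (2Z,4R)-2-(bromomethyl)-4-(tert-butyldimethylsilyloxy)-4-{(2R,3R)-3-[(4R,5R)-6-hydroxy-4-methyl-5-(triethylsilyloxy)hexyl]-3-methyloxiran-2-yl}but-2-enoate | OC[C@H](O[Si](CC)(CC)CC)[C@H](C)CCC[C@@]1(C)O[C@@H]1[C@H](O[Si](C)(C)C(C)(C)C)/C=C(\CBr)C(=O)OC
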